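## The problem

trans-δ-Viniferin 19 is a 2,3-diaryl-2,3-dihydrobenzofuran. Benzene ring B is fused through C3a and C7a to the O1–C2–C3 unit; C2 carries a 4-hydroxyphenyl group, C3 a 3,5-dihydroxyphenyl group and C5 an (E)-3,5-dihydroxystyryl arm. The two adjacent stereocentres must be 2S,3S with the aryl groups trans. They are not equivalent: C2 is a para-oxygenated benzylic ether carbon that can ionise and re-close, so it can follow C3 to the more stable trans arrangement, whereas C3 must be correct from the moment it is made. Five phenols, two nucleophilic resorcinol rings and a stilbene para to O1 exclude oxidants, hydrogenation and hot protic acid late in the route, so the phenols travel as methyl ethers and the alkene is made late from a C5 aldehyde. The feature that opens the plan is that the six carbons of ring B divide into three two-carbon units: C7a–C7 on O1, C3a–C4 on C3, and C5–C6 carrying the arm. The first two are the ends of a 1,6-diyne whose tether O1–C2–C3 already holds both stereocentres. What remains is an acyclic anti-1,2-diaryl homopropargylic alcohol as a single enantiomer, and control over where the third alkyne places its substituent (C5, not C6).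

## Retrosynthesis

**19 to 16 and 17.** The five O–CH3 bonds are cut last, which leads to pentamethyl ether 18. Cutting the stilbene C=C of 18 gives aldehyde 16 and phosphonate 17. This olefination is preferred to a cross-coupling at C5 because the aldehyde oxidation level comes directly from the ring-forming step and the E geometry is reliable. The forward steps must leave the C2–O1 bond and the alkene intact.

**16 to 14.** The formyl group is traced back to a diethyl acetal and the hydrogen on C7 to a silyl group, which gives 14. The precursor is no simpler in skeleton, but the acetal is the form in which the C5 carbon can be brought in on an alkyne, and the silyl group is what directs it there. The forward step needs one acid treatment that hydrolyses the acetal and cleaves the aryl–silicon bond ortho to O1.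

**14 to 12 and 13 (key disconnection).** Three ring-B bonds are cut at once: C3a–C7a, C4–C5 and C6–C7. Cuts at O1–C7a or C3–C3a would need a pre-functionalised arene and would leave the trans relationship to a ring-closing step. Here both rings appear in one operation from acyclic diyne 12 and alkyne 13, with both stereocentres as spectators on the tether. The forward reaction must favour cross- over homo-trimerisation, must place the acetal carbon on C5, and must run near room temperature because 12 is a benzylic ynol ether.

**12 to 7.** The C–H terminus of 12 is traced back to the trimethylsilyl alkyne in 11. The O–C(sp) bond of the ynol ether is then cut through lithium acetylide 10 and chloroalkyne 9 to dichlorovinyl ether 8, and from there to alcohol 7. Two different silyl groups are needed so that one alkyne can be unmasked while the other keeps its blocking group. The forward steps must not break the C1–O bond or deprotonate the benzylic, propargylic C2–H.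

**7 to 4 and 5.** The C1–C2 bond is cut to give 4-methoxybenzaldehyde 5 and allenylzinc 6, which is generated from mesylate 4. An aldol-type cut was considered, but it would need the alkyne to be built afterwards next to an epimerisable centre. This cut sets both stereocentres from the single stereocentre of 4. The forward reaction must transfer chirality cleanly and give the anti diastereomer.

**4 to 1 and 2.** Mesylate 4 comes from propargylic alcohol 3, whose C–C(sp) bond is cut to give 3,5-dimethoxybenzaldehyde 1 and trimethylsilylacetylene 2. A ynone reduction was the neighbouring option, but an aryl alkynyl ketone offers a reduction catalyst two competing π-substituents, and the direct addition is one step shorter. The forward reaction must give one enantiomer of a secondary aryl propargylic alcohol.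

## Roads not taken

**Alternative 1:** The cut is at C3–C3a, made by oxidative ring contraction of the enantioenriched flavanone A1. A hypervalent iodine oxidant of the ArI(OAc)2 type in acidified orthoformate forms the enol ether, iodinates C3 and triggers migration of the ring-B carbon from C4 to C3. The pyranone contracts to the trans dihydrobenzofuran ester A2 and C4 leaves as the ester carbon. Its merits are that C2 comes from a readily made flavanone and controls C3, and that the bromide at C5 is a handle for a Heck-type attachment of the arm. Its weak point for this target is that C3 ends with a methoxycarbonyl group where an aryl ring is needed. Turning that ester into a 3,5-dimethoxyphenyl ring at a centre that is α to a carbonyl and β to an aryloxy leaving group risks epimerisation and ring opening and costs several steps. The electron-rich 4-methoxyphenyl ring may also compete for the oxidant. Against the chosen plan, this road reaches the bicyclic core faster and by a well-known rearrangement, but the chosen plan has both aryl groups in place before any ring is closed.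

**Alternative 2:** The cuts are at C3a–C4 and C7–C7a, and ring B is built on the silyl ketene acetal A3 with methyl coumalate A4. An inverse-demand Diels–Alder reaction on heating, loss of CO2 and loss of silanol give the C5 ester A5. Regiochemistry is better secured here than in the chosen plan: the polarity of A4 puts the ester on C5 with no directing group, no metal and no later desilylation, and no sensitive ynol ether is carried. The weak points are the heat needed for a hindered ketene acetal next to the C3 aryl group, the elimination required to aromatise, and two redox steps from ester A5 to the aldehyde. A3 also needs the same anti diad plus a lactone carbonyl, so nothing is saved in the stereochemical part. The chosen plan sets against this a catalytic step at room temperature that delivers the aldehyde oxidation level directly; it pays with a silyl director and its removal.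

**Alternative 3:** The cut is at C2–C3, formed by insertion of a donor/donor rhodium carbene into the benzylic ether C–H bond. A chiral dirhodium carboxylate of the Rh2(O2CR*)4 type decomposes the diaryldiazomethane A6 and closes the dihydrofuran to the cis product A7. This road is shorter than the chosen one, creates both stereocentres in one catalytic enantioselective step, and carries a C5 bromide for the arm. Its weak points are that it gives the cis (2R,3S) isomer, so C2 must later be inverted by acid-mediated ring opening and re-closure. It also needs a diazo compound, and its selectivity depends on the match of catalyst and substrate. In step economy it is better than the chosen plan. The chosen plan sets against it a trans ring that follows directly from an acyclic anti diad without epimerisation, no diazo intermediate, and a ring B assembled late from simple alkynes.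

Key step: step 7

Assumption: the (S,S) antipode of the ProPhenol ligand is taken to deliver the R alcohol 3 from this aromatic aldehyde; if the sense of addition is the opposite, the (R,R) ligand is used and nothing else changes.

## Route

Step 1
Reactants: 1 3,5-dimethoxybenzaldehyde; 2 trimethylsilylacetylene
Product: 3 (R)-1-(3,5-dimethoxyphenyl)-3-(trimethylsilyl)prop-2-yn-1-ol
Conditions: 2 (3 equiv), Me2Zn (3 equiv), (S,S)-ProPhenol (10 mol %), Ph3P=O (20 mol %), toluene, 0 °C
Reagents that add atoms: none
Why: Zinc–ProPhenol-catalysed enantioselective alkynylation of an aromatic aldehyde; the dinuclear zinc complex holds the aldehyde and the alkynylzinc and delivers the alkynyl group to one carbonyl face, which sets the carbinol centre as R.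

Step 2
Reactants: 3 (R)-1-(3,5-dimethoxyphenyl)-3-(trimethylsilyl)prop-2-yn-1-ol
Product: 4 (R)-1-(3,5-dimethoxyphenyl)-3-(trimethylsilyl)prop-2-yn-1-yl methanesulfonate
Conditions: MsCl, Et3N, CH2Cl2, −78 °C; cold aqueous work-up, used at once without chromatography
Reagents that add atoms: methanesulfonyl chloride, CS(=O)(=O)Cl
Why: O-sulfonylation of a secondary alcohol leaves the C–O bond and its configuration untouched; the meta-methoxy groups do not stabilise a benzylic cation, which limits ionisation of the cold mesylate.

Step 3
Reactants: 4 (R)-1-(3,5-dimethoxyphenyl)-3-(trimethylsilyl)prop-2-yn-1-yl methanesulfonate; 5 4-methoxybenzaldehyde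
Product: 7 (1S,2S)-2-(3,5-dimethoxyphenyl)-1-(4-methoxyphenyl)-4-(trimethylsilyl)but-3-yn-1-ol (anti), via allenylzinc 6 (not isolated)
Conditions: Pd(OAc)2 (5 mol %), PPh3 (5 mol %), Et2Zn (3 equiv), THF, −78 → −20 °C
Reagents that add atoms: none
Why: Palladium-catalysed zinc umpolung of a propargylic mesylate: zerovalent palladium displaces the mesylate in an anti SN2' sense, and transmetalation with retention gives allenylzinc 6. 6 adds to 5 through a closed six-membered SE2' transition state with the aldehyde aryl group turned away from the 3,5-dimethoxyphenyl group, so net inversion at the former carbinol carbon sets C2 and the transition state sets C1 anti to it.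

Step 4
Reactants: 7 (1S,2S)-2-(3,5-dimethoxyphenyl)-1-(4-methoxyphenyl)-4-(trimethylsilyl)but-3-yn-1-ol
Product: 8 (1S,2S)-1-[(E)-1,2-dichloroethenyloxy]-2-(3,5-dimethoxyphenyl)-1-(4-methoxyphenyl)-4-(trimethylsilyl)but-3-yne, the (E)-1,2-dichlorovinyl ether of 7
Conditions: KH (1.5 equiv), THF, 0 °C; ClCH=CCl2 (1.1 equiv), −50 °C → rt
Reagents that add atoms: trichloroethylene, ClC=C(Cl)Cl
Why: Anti addition of the potassium alkoxide to dichloroacetylene generated in the flask, then protonation, gives the E dichlorovinyl ether; this is the standard entry to ynol ethers of secondary and benzylic alcohols, and no bond at C1 or C2 is broken.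

Step 5
Reactants: 8 (E)-1,2-dichlorovinyl ether of 7
Product: 11 (1S,2S)-2-(3,5-dimethoxyphenyl)-1-(4-methoxyphenyl)-4-(trimethylsilyl)but-3-yn-1-yl (triisopropylsilyl)ethynyl ether, via chloroethynyl ether 9 (not isolated), via lithium acetylide 10 (not isolated)
Conditions: n-BuLi (2.2 equiv), THF, −78 °C; i-Pr3SiOTf (1.3 equiv), −78 → −30 °C
Reagents that add atoms: triisopropylsilyl trifluoromethanesulfonate, CC(C)[Si](OS(=O)(=O)C(F)(F)F)(C(C)C)C(C)C
Why: Dehydrochlorination and chlorine–lithium exchange route to ynol ethers: deprotonation of the vinylic C–H and loss of LiCl give 9, exchange gives 10, and the silyl triflate caps the acetylide carbon. At −78 °C the silyl-capped alkyne and the C2–H are not attacked.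

Step 6
Reactants: 11 (1S,2S)-2-(3,5-dimethoxyphenyl)-1-(4-methoxyphenyl)-4-(trimethylsilyl)but-3-yn-1-yl (triisopropylsilyl)ethynyl ether
Product: 12 (1S,2R)-2-(3,5-dimethoxyphenyl)-1-(4-methoxyphenyl)but-3-yn-1-yl (triisopropylsilyl)ethynyl ether (anti diyne)
Conditions: K2CO3 (0.3 equiv), MeOH/THF (1:1), 0 °C
Reagents that add atoms: none
Why: Methoxide-mediated protodesilylation of an alkynylsilane is far faster for trimethylsilyl than for triisopropylsilyl, so only the all-carbon alkyne is unmasked; mild base at 0 °C should neither isomerise the propargylic centre nor add to the ynol ether. The descriptor at C2 changes to R only because the ethynyl group now ranks below the aryl group.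

Step 7
Reactants: 12 (1S,2R)-2-(3,5-dimethoxyphenyl)-1-(4-methoxyphenyl)but-3-yn-1-yl (triisopropylsilyl)ethynyl ether; 13 3,3-diethoxyprop-1-yne
Product: 14 (2S,3S)-5-(diethoxymethyl)-3-(3,5-dimethoxyphenyl)-2-(4-methoxyphenyl)-7-(triisopropylsilyl)-2,3-dihydrobenzofuran (trans)
Conditions: RhCl(PPh3)3 (10 mol %), 13 (5 equiv), toluene, 25 °C
Reagents that add atoms: none
Why: Loss of a phosphine from RhCl(PPh3)3 gives a monovalent rhodium centre that binds both alkynes of 12 and couples them oxidatively to a trivalent rhodacyclopentadiene; this forms C3a–C7a and closes the dihydrofuran ring across the three-atom tether O1–C2–C3. Coordination and insertion of 13, then C–C reductive elimination, form C4–C5 and C6–C7, release aromatic ring B and return monovalent rhodium. The closest known reaction type is the crossed (2+2+2) cycloaddition of heteroatom-tethered 1,6-diynes (ynamide and alkynyl ether diynes) with terminal alkynes under RhCl(PPh3)3 or Cp*RuCl(cod) near room temperature. The five-membered ring thus closes by metal-templated oxidative cyclisation of a 1,6-diyne and the six-membered ring by the three-component union itself. No stereocentre is made: C2 and C3 sit on the tether, are neither ionised nor deprotonated under neutral rhodium catalysis, and the anti diad of 12 is carried into the trans ring of 14. Cross- over homo-coupling is secured by the tether, which makes the oxidative coupling intramolecular, and by the excess of 13. The acetal carbon is steered to C5 by the triisopropylsilyl group: it shields the rhodium–C7 bond, so 13 inserts with its unsubstituted carbon next to C7 (becoming C6) and its substituted carbon bonding to the unhindered C4. The same silyl group stabilises the ynol ether, and 25 °C lies below the temperature at which benzylic alkynyl ethers rearrange sigmatropically.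

Step 8
Reactants: 14 (2S,3S)-5-(diethoxymethyl)-3-(3,5-dimethoxyphenyl)-2-(4-methoxyphenyl)-7-(triisopropylsilyl)-2,3-dihydrobenzofuran
Product: 16 (2S,3S)-3-(3,5-dimethoxyphenyl)-2-(4-methoxyphenyl)-2,3-dihydrobenzofuran-5-carbaldehyde, via silyl aldehyde 15 (not isolated)
Conditions: CF3CO2H/H2O (10:1), CH2Cl2, 0 °C → rt
Reagents that add atoms: water, O
Why: Aqueous acid hydrolyses the diethyl acetal to 15; ipso-protonation at C7, which is ortho to O1 and stabilised by the β-silicon, followed by loss of the silyl group completes an acid protodesilylation of an arylsilane. Water intercepts the oxocarbenium ion before it can alkylate a dimethoxyphenyl ring, and any reversible ionisation at C2 re-closes to the trans isomer with C3 untouched.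

Step 9
Reactants: 16 (2S,3S)-3-(3,5-dimethoxyphenyl)-2-(4-methoxyphenyl)-2,3-dihydrobenzofuran-5-carbaldehyde; 17 diethyl (3,5-dimethoxybenzyl)phosphonate
Product: 18 (2S,3S)-3-(3,5-dimethoxyphenyl)-5-[(E)-2-(3,5-dimethoxyphenyl)ethenyl]-2-(4-methoxyphenyl)-2,3-dihydrobenzofuran
Conditions: 17, KOt-Bu, THF, 0 °C; then 16, 0 °C → rt
Reagents that add atoms: none
Why: Horner–Wadsworth–Emmons olefination of a non-enolisable aromatic aldehyde with a benzylphosphonate anion gives the E stilbene; the C3–H is not acidified by the formyl group (meta relationship through C3a), so the preformed anion should leave the stereocentres alone.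

Step 10
Reactants: 18 (2S,3S)-3-(3,5-dimethoxyphenyl)-5-[(E)-2-(3,5-dimethoxyphenyl)ethenyl]-2-(4-methoxyphenyl)-2,3-dihydrobenzofuran
Product: 19 (2S,3S)-trans-δ-viniferin, 5-[(2S,3S)-5-[(E)-2-(3,5-dihydroxyphenyl)ethenyl]-2-(4-hydroxyphenyl)-2,3-dihydrobenzofuran-3-yl]benzene-1,3-diol
Conditions: BBr3 (8 equiv), CH2Cl2, −78 → 0 °C; MeOH quench, aqueous NaHCO3 work-up
Reagents that add atoms: none
Why: Lewis-acid cleavage of aryl methyl ethers: bromide attacks the methyl group of each boron-complexed ether and hydrolysis frees the phenols. Stilbenes of the resveratrol type tolerate BBr3 at low temperature, and reversible opening at C2 can only re-close to the more stable trans isomer because C3 stays fixed.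

## Compound list

1 | 3,5-dimethoxybenzaldehyde | COc1cc(C=O)cc(OC)c1 | starting material
2 | trimethylsilylacetylene | C#C[Si](C)(C)C | starting material
3 | (R)-1-(3,5-dimethoxyphenyl)-3-(trimethylsilyl)prop-2-yn-1-ol | O[C@H](c1cc(OC)cc(OC)c1)C#C[Si](C)(C)C | intermediate
4 | (R)-1-(3,5-dimethoxyphenyl)-3-(trimethylsilyl)prop-2-yn-1-yl methanesulfonate | CS(=O)(=O)O[C@H](c1cc(OC)cc(OC)c1)C#C[Si](C)(C)C | intermediate
5 | 4-methoxybenzaldehyde | COc1ccc(C=O)cc1 | starting material
6 | ethyl[(aS)-3-(3,5-dimethoxyphenyl)-1-(trimethylsilyl)propa-1,2-dien-1-yl]zinc | CC[Zn]C([Si](C)(C)C)=[C@@]=C([H])c1cc(OC)cc(OC)c1 | intermediate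
7 | (1S,2S)-2-(3,5-dimethoxyphenyl)-1-(4-methoxyphenyl)-4-(trimethylsilyl)but-3-yn-1-ol (anti) | COc1ccc([C@@H](O)[C@H](C#C[Si](C)(C)C)c2cc(OC)cc(OC)c2)cc1 | intermediate
8 | (1S,2S)-1-[(E)-1,2-dichloroethenyloxy]-2-(3,5-dimethoxyphenyl)-1-(4-methoxyphenyl)-4-(trimethylsilyl)but-3-yne | COc1ccc([C@@H](O/C(Cl)=C\Cl)[C@H](C#C[Si](C)(C)C)c2cc(OC)cc(OC)c2)cc1 | intermediate
9 | (1S,2S)-1-(chloroethynyloxy)-2-(3,5-dimethoxyphenyl)-1-(4-methoxyphenyl)-4-(trimethylsilyl)but-3-yne | COc1ccc([C@@H](OC#CCl)[C@H](C#C[Si](C)(C)C)c2cc(OC)cc(OC)c2)cc1 | intermediate
10 | (1S,2S)-2-(3,5-dimethoxyphenyl)-1-(lithioethynyloxy)-1-(4-methoxyphenyl)-4-(trimethylsilyl)but-3-yne | COc1ccc([C@@H](OC#C[Li])[C@H](C#C[Si](C)(C)C)c2cc(OC)cc(OC)c2)cc1 | intermediate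
11 | (1S,2S)-2-(3,5-dimethoxyphenyl)-1-(4-methoxyphenyl)-4-(trimethylsilyl)but-3-yn-1-yl (triisopropylsilyl)ethynyl ether | COc1ccc([C@@H](OC#C[Si](C(C)C)(C(C)C)C(C)C)[C@H](C#C[Si](C)(C)C)c2cc(OC)cc(OC)c2)cc1 | intermediate
12 | (1S,2R)-2-(3,5-dimethoxyphenyl)-1-(4-methoxyphenyl)but-3-yn-1-yl (triisopropylsilyl)ethynyl ether (anti) | COc1ccc([C@@H](OC#C[Si](C(C)C)(C(C)C)C(C)C)[C@H](C#C)c2cc(OC)cc(OC)c2)cc1 | intermediate
13 | 3,3-diethoxyprop-1-yne | C#CC(OCC)OCC | starting material
14 | (2S,3S)-5-(diethoxymethyl)-3-(3,5-dimethoxyphenyl)-2-(4-methoxyphenyl)-7-(triisopropylsilyl)-2,3-dihydrobenzofuran (trans) | COc1ccc([C@H]2Oc3c([Si](C(C)C)(C(C)C)C(C)C)cc(C(OCC)OCC)cc3[C@@H]2c2cc(OC)cc(OC)c2)cc1 | intermediate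
15 | (2S,3S)-3-(3,5-dimethoxyphenyl)-2-(4-methoxyphenyl)-7-(triisopropylsilyl)-2,3-dihydrobenzofuran-5-carbaldehyde | COc1ccc([C@H]2Oc3c([Si](C(C)C)(C(C)C)C(C)C)cc(C=O)cc3[C@@H]2c2cc(OC)cc(OC)c2)cc1 | intermediate
16 | (2S,3S)-3-(3,5-dimethoxyphenyl)-2-(4-methoxyphenyl)-2,3-dihydrobenzofuran-5-carbaldehyde | COc1ccc([C@H]2Oc3ccc(C=O)cc3[C@@H]2c2cc(OC)cc(OC)c2)cc1 | intermediate
17 | diethyl (3,5-dimethoxybenzyl)phosphonate | CCOP(=O)(Cc1cc(OC)cc(OC)c1)OCC | starting material
18 | (2S,3S)-3-(3,5-dimethoxyphenyl)-5-[(E)-2-(3,5-dimethoxyphenyl)ethenyl]-2-(4-methoxyphenyl)-2,3-dihydrobenzofuran | COc1ccc([C@H]2Oc3ccc(/C=C/c4cc(OC)cc(OC)c4)cc3[C@@H]2c2cc(OC)cc(OC)c2)cc1 | intermediate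
19 | (2S,3S)-trans-δ-viniferin | Oc1ccc([C@H]2Oc3ccc(/C=C/c4cc(O)cc(O)c4)cc3[C@@H]2c2cc(O)cc(O)c2)cc1 | target

## Step count and least certain steps

Total: 10 steps. Longest linear sequence: 10 steps (1 to 19); 2, 5, 13 and 17 enter as purchased compounds.

**Step 7 (key step).** The most likely failure is slow oxidative coupling at the alkyne that carries the bulky silyl group. Oligomerisation of 13 would then consume the partner, and raising the temperature would bring loss of the benzylic ynol ether by sigmatropic rearrangement or retro-ene fragmentation. A second risk is partial delivery of the acetal carbon to C6. Cp*RuCl(cod) in 1,2-dichloroethane at room temperature is the first remedy but only changes the catalyst. The fallback changes the substrate design and sets out from 8. Treatment with n-BuLi and then Et3SiOTf should give the triethylsilyl ynol ether F1. K2CO3 in methanol at −10 °C, where the trimethylsilyl group on the all-carbon alkyne should still be lost faster, should give the terminal diyne F2. Cycloaddition with 13 under the conditions of step 7 should give the 7-triethylsilyl cycloadduct F3, whose smaller silyl group shields the rhodium less but still sits next to C6. Aqueous CF3CO2H then hydrolyses the acetal and cleaves the aryl–triethylsilyl bond more easily than the triisopropylsilyl analogue, and the route is rejoined at 16.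

**Step 3.** The likely failures are loss of enantiopurity, through ionisation of the benzylic propargylic mesylate before oxidative addition or through racemisation of the aryl-substituted allenylzinc, and erosion of anti selectivity with an aromatic aldehyde. The fallback sets out from 3 and uses a configurationally stable boron reagent. ClCO2Me and pyridine should give the methyl carbonate F4. Borylation with B2pin2 under CuCl/Xantphos/NaOt-Bu in THF, an anti SN2' process, should give the allenylboronate F5, which can be purified. F5 should add to 5 in toluene at 50 °C (or at room temperature with diphenyl phosphate as catalyst) through the same closed SE2' transition state, and oxidative work-up is not needed. The route is rejoined at 7.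

**Step 4.** The likely failures are fragmentation of the potassium alkoxide by retro-propargylation (expulsion of the benzylic, propargylic carbanion), silyl transfer from the alkyne to the alkoxide, or base-induced elimination before the oxygen is vinylated. The fallback sets out from 7 and avoids a free alkoxide. Formic acetic anhydride and pyridine should give the formate F6. Dichloromethylenation of the formyl group with PPh3/CCl4 in THF should give the 2,2-dichlorovinyl ether F7. n-BuLi (2.2 equiv) at −78 °C then passes through 9 and 10, and i-Pr3SiOTf returns the route at 11.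

**Step 10.** The likely failures are ionisation of the C2–O1 bond followed by cationic capture, acid-triggered cyclisation or oligomerisation of the electron-rich stilbene, and incomplete cleavage of five ethers. The fallback sets out from 16 and moves the Lewis-acid step to a stage without the alkene. BBr3 on 16 should give the triphenol aldehyde F8, in which the formyl group para to O1 makes that oxygen a poorer Lewis base. Silylation with t-BuMe2SiCl and imidazole should give the tris-silyl ether F9. Olefination with the silyl-protected phosphonate F10 and NaH in THF should give the penta-silyl ether F11. Buffered fluoride (Bu4NF/AcOH, THF, 0 °C) then frees all five phenols under near-neutral conditions and returns the route at 19.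

## Further compounds

F1 | step 7 | (1S,2S)-2-(3,5-dimethoxyphenyl)-1-(4-methoxyphenyl)-4-(trimethylsilyl)but-3-yn-1-yl (triethylsilyl)ethynyl ether | COc1ccc([C@@H](OC#C[Si](CC)(CC)CC)[C@H](C#C[Si](C)(C)C)c2cc(OC)cc(OC)c2)cc1
F2 | step 7 | (1S,2R)-2-(3,5-dimethoxyphenyl)-1-(4-methoxyphenyl)but-3-yn-1-yl (triethylsilyl)ethynyl ether | COc1ccc([C@@H](OC#C[Si](CC)(CC)CC)[C@H](C#C)c2cc(OC)cc(OC)c2)cc1
F3 | step 7 | (2S,3S)-5-(diethoxymethyl)-3-(3,5-dimethoxyphenyl)-2-(4-methoxyphenyl)-7-(triethylsilyl)-2,3-dihydrobenzofuran | COc1ccc([C@H]2Oc3c([Si](CC)(CC)CC)cc(C(OCC)OCC)cc3[C@@H]2c2cc(OC)cc(OC)c2)cc1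
F4 | step 3 | (R)-1-(3,5-dimethoxyphenyl)-3-(trimethylsilyl)prop-2-yn-1-yl methyl carbonate | COC(=O)O[C@H](c1cc(OC)cc(OC)c1)C#C[Si](C)(C)C
F5 | step 3 | 2-[(aR)-3-(3,5-dimethoxyphenyl)-1-(trimethylsilyl)propa-1,2-dien-1-yl]-4,4,5,5-tetramethyl-1,3,2-dioxaborolane (same spatial arrangement as 6) | B1(OC(C)(C)C(C)(C)O1)C([Si](C)(C)C)=[C@@]=C([H])c1cc(OC)cc(OC)c1
F6 | step 4 | (1S,2S)-2-(3,5-dimethoxyphenyl)-1-(4-methoxyphenyl)-4-(trimethylsilyl)but-3-yn-1-yl formate | COc1ccc([C@@H](OC=O)[C@H](C#C[Si](C)(C)C)c2cc(OC)cc(OC)c2)cc1
F7 | step 4 | (1S,2S)-1-(2,2-dichloroethenyloxy)-2-(3,5-dimethoxyphenyl)-1-(4-methoxyphenyl)-4-(trimethylsilyl)but-3-yne | COc1ccc([C@@H](OC=C(Cl)Cl)[C@H](C#C[Si](C)(C)C)c2cc(OC)cc(OC)c2)cc1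
F8 | step 10 | (2S,3S)-3-(3,5-dihydroxyphenyl)-2-(4-hydroxyphenyl)-2,3-dihydrobenzofuran-5-carbaldehyde | Oc1ccc([C@H]2Oc3ccc(C=O)cc3[C@@H]2c2cc(O)cc(O)c2)cc1
F9 | step 10 | (2S,3S)-3-[3,5-bis(tert-butyldimethylsilyloxy)phenyl]-2-[4-(tert-butyldimethylsilyloxy)phenyl]-2,3-dihydrobenzofuran-5-carbaldehyde | CC(C)(C)[Si](C)(C)Oc1ccc([C@H]2Oc3ccc(C=O)cc3[C@@H]2c2cc(O[Si](C)(C)C(C)(C)C)cc(O[Si](C)(C)C(C)(C)C)c2)cc1
F10 | step 10 | diethyl [3,5-bis(tert-butyldimethylsilyloxy)benzyl]phosphonate | CCOP(=O)(Cc1cc(O[Si](C)(C)C(C)(C)C)cc(O[Si](C)(C)C(C)(C)C)c1)OCC
F11 | step 10 | penta-O-(tert-butyldimethylsilyl) ether of (2S,3S)-trans-δ-viniferin | CC(C)(C)[Si](C)(C)Oc1ccc([C@H]2Oc3ccc(/C=C/c4cc(O[Si](C)(C)C(C)(C)C)cc(O[Si](C)(C)C(C)(C)C)c4)cc3[C@@H]2c2cc(O[Si](C)(C)C(C)(C)C)cc(O[Si](C)(C)C(C)(C)C)c2)cc1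
A1 | alternative 1 | (S)-6-bromo-2-(4-methoxyphenyl)chroman-4-one | COc1ccc([C@H]2Oc3ccc(Br)cc3C(=O)C2)cc1
A2 | alternative 1 | methyl (2S,3S)-5-bromo-2-(4-methoxyphenyl)-2,3-dihydrobenzofuran-3-carboxylate (trans) | COc1ccc([C@H]2Oc3ccc(Br)cc3[C@@H]2C(=O)OC)cc1
A3 | alternative 2 | {[(4R,5S)-4-(3,5-dimethoxyphenyl)-5-(4-methoxyphenyl)-4,5-dihydrofuran-2-yl]oxy}trimethylsilane (trans) | COc1ccc([C@H]2OC(O[Si](C)(C)C)=C[C@@H]2c2cc(OC)cc(OC)c2)cc1
A4 | alternative 2 | methyl coumalate (methyl 2-oxo-2H-pyran-5-carboxylate) | COC(=O)c1ccc(=O)oc1
A5 | alternative 2 | methyl (2S,3S)-3-(3,5-dimethoxyphenyl)-2-(4-methoxyphenyl)-2,3-dihydrobenzofuran-5-carboxylate (trans) | COc1ccc([C@H]2Oc3ccc(C(=O)OC)cc3[C@@H]2c2cc(OC)cc(OC)c2)cc1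
A6 | alternative 3 | 4-bromo-2-[diazo(3,5-dimethoxyphenyl)methyl]-1-[(4-methoxybenzyl)oxy]benzene | COc1ccc(COc2ccc(Br)cc2C(=[N+]=[N-])c2cc(OC)cc(OC)c2)cc1
A7 | alternative 3 | (2R,3S)-5-bromo-3-(3,5-dimethoxyphenyl)-2-(4-methoxyphenyl)-2,3-dihydrobenzofuran (cis) | COc1ccc([C@@H]2Oc3ccc(Br)cc3[C@@H]2c2cc(OC)cc(OC)c2)cc1
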